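**Retrosynthetic overview**
1. The C1 2-methylpropanoyl group is removed (bridgehead acylation comes last) and the C7 prenyl group is traced back to a C7 formyl group; this leads to bicyclic aldehyde 11, which already holds the bicyclo[3.3.1]nonane-2,4,9-trione core with C1, C5 and C7 set.
2. 11 is opened at C5–C6 (dearomatising intramolecular Michael addition) and at C6–C7 (aldol condensation with formaldehyde); both bonds are made in one amine-catalysed cascade from lactol 8, a flat, fully substituted phloroglucinol.
3. 8 comes from dihydrocoumarin 7, whose temporary lactone ring carries the C1–C8 bond; 7 comes from double C-prenylation of 3, and 3 from phloroglucinol and methyl 3-methylbut-2-enoate (Friedel–Crafts annulation).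
4. Order of rings: ring C1–C2–C3–C4–C5–C9 is bought as the arene; the temporary lactone ring is closed in step 1 and opened in step 4; ring C1–C8–C7–C6–C5–C9 is closed last, in the key step, by the C5–C6 bond.
5. Enabling feature: the 1,3,5-trioxygenated ring (O on C2, C4, C9) lets C1 switch to its sp3 keto tautomer. This turns the C8 tether axial and makes C5, the enol carbon between C4–O and C9–O, a carbon nucleophile that reaches C6; C3 and C5 are enantiotopic, so only one π-face has to be chosen.

Key step: step 4

Remark: the bicyclic compounds are numbered as the target (C1 = bridgehead that finally carries the 2-methylpropanoyl group, C5 = prenylated bridgehead, C9 = bridging carbonyl); each vinylogous acid is written as one enol tautomer of an equilibrating pair, and the SMILES strings define the configurations.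

**Step 1**
Reactants: 1 benzene-1,3,5-triol (phloroglucinol), 2 methyl 3-methylbut-2-enoate
Product: 3 5,7-dihydroxy-4,4-dimethyl-3,4-dihydro-2H-chromen-2-one
Conditions: MeSO3H, 70 °C, 1 in excess
Reagents that add atoms: methyl 3-methylbut-2-enoate (compound 2), COC(=O)C=C(C)C
Why: Under non-acylating Brønsted-acid conditions the very electron-rich arene should add to the β,β-dimethyl carbon of the protonated enoate (Friedel–Crafts conjugate alkylation) and the adjacent phenol then lactonise with loss of methanol, the gem-dimethyl dihydrocoumarin annulation known for activated phenols, which forms the quaternary C8 and the C1–C8 bond while excess arene suppresses a second annulation.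

**Step 2**
Reactants: 3 5,7-dihydroxy-4,4-dimethyl-3,4-dihydro-2H-chromen-2-one, 4 1-bromo-3-methylbut-2-ene (prenyl bromide)
Product: 7 5,7-dihydroxy-4,4-dimethyl-6,8-bis(3-methylbut-2-en-1-yl)-3,4-dihydro-2H-chromen-2-one, via ring-opened hydroxy acid 5 (not isolated), via diprenylated hydroxy acid 6 (not isolated)
Conditions: KOH (aq, degassed), 4 (2.2 equiv), 0 °C to rt; then HCl (aq) to pH 1
Reagents that add atoms: 1-bromo-3-methylbut-2-ene (compound 4), CC(C)=CCBr
Why: Aqueous hydroxide opens the lactone to phenolate 5, whose two unsubstituted ring carbons should be C-prenylated (SN2 C-alkylation of a phloroglucinolate in a protic medium, the standard entry to prenylated phloroglucinols), and acidification of 6 re-closes the lactone, a ring closure that the gem-dimethyl group makes spontaneous.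

**Step 3**
Reactants: 7 5,7-dihydroxy-4,4-dimethyl-6,8-bis(3-methylbut-2-en-1-yl)-3,4-dihydro-2H-chromen-2-one
Product: 8 4,4-dimethyl-6,8-bis(3-methylbut-2-en-1-yl)-3,4-dihydro-2H-chromene-2,5,7-triol (lactol, racemic at the hemiacetal carbon)
Conditions: i-Bu2AlH (3.5 equiv), CH2Cl2, −78 °C; aq. potassium sodium tartrate
Reagents that add atoms: none
Why: Partial reduction of an aryl lactone to the lactol with i-Bu2AlH at −78 °C is a standard transformation, the tetrahedral aluminate being stable at low temperature and the cyclic hemiacetal being favoured by the gem-dimethyl group, while the two phenols are carried through as aluminium phenolates.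

**Step 4**
Reactants: 8 4,4-dimethyl-6,8-bis(3-methylbut-2-en-1-yl)-3,4-dihydro-2H-chromene-2,5,7-triol, 9 formaldehyde (37 % aqueous solution, 1.1 equiv)
Product: 11 (1S,5R,7S)-4-hydroxy-8,8-dimethyl-3,5-bis(3-methylbut-2-en-1-yl)-2,9-dioxobicyclo[3.3.1]non-3-ene-7-carbaldehyde, via 2-methylidene aldehyde 10 (not isolated)
Conditions: (R)-2-[diphenyl(trimethylsilyloxy)methyl]pyrrolidine (20 mol %), PhCO2H (20 mol %), PhMe, 0 °C to rt
Reagents that add atoms: formaldehyde (compound 9), C=O
Why: Proposed new method: the amine condenses with the open hydroxy-aldehyde form of 8 to an enamine that adds to formaldehyde and loses water (aldol condensation) to give 10 as its catalyst-bound 2-methylidene iminium ion, whose CH2 terminus C6 is then attacked by ring carbon C5 of the C1-keto tautomer of the phloroglucinol in an intramolecular dearomatising Michael addition, and hydrolysis of the product enamine returns the catalyst; the closest known reaction types are the amine-catalysed α-methylenation of aldehydes, iminium-catalysed enantioselective Friedel–Crafts-type conjugate additions of electron-rich arenes to enals and the base-mediated dearomatising Michael annulation of acylphloroglucinols with 2-methylidene aldehydes. The ring C1–C8–C7–C6–C5–C9 is closed in a 6-endo-trig mode with C5–C6 as its last bond, through a chair in which C8 and C6 stand axial on the former arene ring. C5 and C1 are fixed together by the π-face of the planar iminium ion on which the arene has to stack, and the diphenyl(silyloxy)methyl group of the (R)-catalyst is expected to block one face (E-iminium with the methylidene group syn to nitrogen) so that the (1S,5R) core results. C7 is set afterwards under thermodynamic control, the formyl group epimerising through its enamine to the exo, equatorial position that avoids the transannular contact with C3. The step needs C- over O-alkylation and conjugate over direct addition: chroman formation by the phenolic oxygens, attack at the iminium carbon and aldol capture of the endo-formyl epimer by C3 are all reversible, whereas the C5–C6 adduct is a stable vinylogous acid, and because C3 and C5 are enantiotopic no regiochemical choice arises. The gem-dimethyl group at C8 favours the folded conformer that brings C6 over C5.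

**Step 5**
Reactants: 11 (1S,5R,7S)-4-hydroxy-8,8-dimethyl-3,5-bis(3-methylbut-2-en-1-yl)-2,9-dioxobicyclo[3.3.1]non-3-ene-7-carbaldehyde, 12 (trimethylsilyl)diazomethane
Product: 13 (1S,5S,7S)-2-methoxy-8,8-dimethyl-3,5-bis(3-methylbut-2-en-1-yl)-4,9-dioxobicyclo[3.3.1]non-2-ene-7-carbaldehyde
Conditions: Me3SiCHN2 (hexane solution), PhMe/MeOH, 0 °C
Reagents that add atoms: (trimethylsilyl)diazomethane (compound 12), C[Si](C)(C)C=[N+]=[N-]
Why: O-Methylation of the vinylogous acid by the diazoalkane (proton transfer, then SN2 on the methyldiazonium ion) should take place at the less hindered oxygen O2, next to the bridgehead C1–H, because O4 is flanked by the quaternary C5 with its prenyl group, and it removes the acidic enol before the basic Wittig steps and the bridgehead lithiation.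

**Step 6**
Reactants: 13 (1S,5S,7S)-2-methoxy-8,8-dimethyl-3,5-bis(3-methylbut-2-en-1-yl)-4,9-dioxobicyclo[3.3.1]non-2-ene-7-carbaldehyde, 14 (methoxymethyl)triphenylphosphonium chloride
Product: 16 2-[(1S,5S,7R)-2-methoxy-8,8-dimethyl-3,5-bis(3-methylbut-2-en-1-yl)-4,9-dioxobicyclo[3.3.1]non-2-en-7-yl]acetaldehyde, via enol ether 15 (not isolated)
Conditions: 14, KN(SiMe3)2, THF, 0 °C; then 13, 0 °C to rt; then HCl (1 M aq), THF, 0 °C
Reagents that add atoms: (methoxymethyl)triphenylphosphonium chloride (compound 14), COC[P+](c1ccccc1)(c1ccccc1)c1ccccc1.[Cl-]; water, O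
Why: Wittig methoxymethylenation of the hindered but reactive aldehyde followed by mild acid hydrolysis of the simple enol ether (far faster than that of the conjugated vinylogous ester) is the classical one-carbon homologation, and the C7 centre, set exo under thermodynamic control in step 4, cannot epimerise further once the carbonyl group has moved one carbon away.

**Step 7**
Reactants: 16 2-[(1S,5S,7R)-2-methoxy-8,8-dimethyl-3,5-bis(3-methylbut-2-en-1-yl)-4,9-dioxobicyclo[3.3.1]non-2-en-7-yl]acetaldehyde, 17 triphenyl(propan-2-yl)phosphonium iodide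
Product: 18 (1S,5S,7S)-2-methoxy-8,8-dimethyl-3,5,7-tris(3-methylbut-2-en-1-yl)bicyclo[3.3.1]non-2-ene-4,9-dione
Conditions: 17, KN(SiMe3)2, THF, 0 °C; then 16, 0 °C to rt
Reagents that add atoms: triphenyl(propan-2-yl)phosphonium iodide (compound 17), CC(C)[P+](c1ccccc1)(c1ccccc1)c1ccccc1.[I-]
Why: Wittig olefination of the unhindered aldehyde with the non-stabilised isopropylidene ylide completes the C7 prenyl group, the hindered C4 and C9 carbonyl groups being inert to the ylide.

**Step 8**
Reactants: 18 (1S,5S,7S)-2-methoxy-8,8-dimethyl-3,5,7-tris(3-methylbut-2-en-1-yl)bicyclo[3.3.1]non-2-ene-4,9-dione, 19 2-methylpropanoyl chloride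
Product: 20 (1S,5R,7S)-2-methoxy-8,8-dimethyl-3,5,7-tris(3-methylbut-2-en-1-yl)-1-(2-methylpropanoyl)bicyclo[3.3.1]non-2-ene-4,9-dione
Conditions: lithium 2,2,6,6-tetramethylpiperidide (1.5 equiv), THF, −78 to −40 °C; then 19, −78 °C to rt
Reagents that add atoms: 2-methylpropanoyl chloride (compound 19), CC(C)C(Cl)=O
Why: Deprotonation of the bridgehead C1–H α to the C9 ketone by the hindered lithium amide (C3 and C5 carry no hydrogen, so no other enolisable position competes) and C-acylation of the resulting pyramidal bridgehead carbanion, which can only react with retention, is the bridgehead lithiation/acylation used on O-methylated bicyclo[3.3.1]nonane-2,4,9-triones, and it sets C1 as in the target.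

**Step 9**
Reactants: 20 (1S,5R,7S)-2-methoxy-8,8-dimethyl-3,5,7-tris(3-methylbut-2-en-1-yl)-1-(2-methylpropanoyl)bicyclo[3.3.1]non-2-ene-4,9-dione
Product: 21 (1R,5R,7S)-4-hydroxy-8,8-dimethyl-3,5,7-tris(3-methylbut-2-en-1-yl)-1-(2-methylpropanoyl)bicyclo[3.3.1]non-3-ene-2,9-dione (target)
Conditions: LiCl, DMSO, 120 °C; then dilute HCl (aq)
Reagents that add atoms: none
Why: Chloride attacks the methyl group of the vinylogous ester in hot DMSO (SN2 O-demethylation of Krapcho type, the standard unmasking of such enol ethers) and the liberated enolate is protonated on work-up, conditions that spare the prenyl groups and the retro-Claisen-prone triketone.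

**Compound list**
1 | benzene-1,3,5-triol (phloroglucinol) | Oc1cc(O)cc(O)c1 | starting material
2 | methyl 3-methylbut-2-enoate | COC(=O)C=C(C)C | starting material
3 | 5,7-dihydroxy-4,4-dimethyl-3,4-dihydro-2H-chromen-2-one | CC1(C)CC(=O)Oc2cc(O)cc(O)c12 | intermediate
4 | 1-bromo-3-methylbut-2-ene | CC(C)=CCBr | starting material
5 | 3-methyl-3-(2,4,6-trihydroxyphenyl)butanoic acid (present as potassium salt, not isolated) | CC(C)(CC(=O)O)c1c(O)cc(O)cc1O | intermediate
6 | 3-methyl-3-[2,4,6-trihydroxy-3,5-bis(3-methylbut-2-en-1-yl)phenyl]butanoic acid (present as potassium salt, not isolated) | CC(C)=CCc1c(O)c(CC=C(C)C)c(O)c(C(C)(C)CC(=O)O)c1O | intermediate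
7 | 5,7-dihydroxy-4,4-dimethyl-6,8-bis(3-methylbut-2-en-1-yl)-3,4-dihydro-2H-chromen-2-one | CC1(C)CC(=O)Oc2c(CC=C(C)C)c(O)c(CC=C(C)C)c(O)c12 | intermediate
8 | 4,4-dimethyl-6,8-bis(3-methylbut-2-en-1-yl)-3,4-dihydro-2H-chromene-2,5,7-triol (lactol, racemic at the hemiacetal carbon) | CC1(C)CC(O)Oc2c(CC=C(C)C)c(O)c(CC=C(C)C)c(O)c12 | intermediate
9 | formaldehyde | C=O | starting material
10 | 3-methyl-2-methylidene-3-[2,4,6-trihydroxy-3,5-bis(3-methylbut-2-en-1-yl)phenyl]butanal (formed as its iminium ion with the catalyst, not isolated) | CC(C)=CCc1c(O)c(CC=C(C)C)c(O)c(C(C)(C)C(=C)C=O)c1O | intermediate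
11 | (1S,5R,7S)-4-hydroxy-8,8-dimethyl-3,5-bis(3-methylbut-2-en-1-yl)-2,9-dioxobicyclo[3.3.1]non-3-ene-7-carbaldehyde | CC(C)=CCC1=C(O)[C@@]2(CC=C(C)C)C[C@H](C=O)C(C)(C)[C@@H](C1=O)C2=O | intermediate
12 | (trimethylsilyl)diazomethane | C[Si](C)(C)C=[N+]=[N-] | starting material
13 | (1S,5S,7S)-2-methoxy-8,8-dimethyl-3,5-bis(3-methylbut-2-en-1-yl)-4,9-dioxobicyclo[3.3.1]non-2-ene-7-carbaldehyde | CC(C)=CCC=1C(=O)[C@@]2(CC=C(C)C)C[C@H](C=O)C(C)(C)[C@@H](C=1OC)C2=O | intermediate
14 | (methoxymethyl)triphenylphosphonium chloride | COC[P+](c1ccccc1)(c1ccccc1)c1ccccc1.[Cl-] | starting material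
15 | (1S,5S,7R)-2-methoxy-7-(2-methoxyethenyl)-8,8-dimethyl-3,5-bis(3-methylbut-2-en-1-yl)bicyclo[3.3.1]non-2-ene-4,9-dione (E/Z mixture, not isolated) | CC(C)=CCC=1C(=O)[C@@]2(CC=C(C)C)C[C@H](C=COC)C(C)(C)[C@@H](C=1OC)C2=O | intermediate
16 | 2-[(1S,5S,7R)-2-methoxy-8,8-dimethyl-3,5-bis(3-methylbut-2-en-1-yl)-4,9-dioxobicyclo[3.3.1]non-2-en-7-yl]acetaldehyde | CC(C)=CCC=1C(=O)[C@@]2(CC=C(C)C)C[C@H](CC=O)C(C)(C)[C@@H](C=1OC)C2=O | intermediate
17 | triphenyl(propan-2-yl)phosphonium iodide | CC(C)[P+](c1ccccc1)(c1ccccc1)c1ccccc1.[I-] | starting material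
18 | (1S,5S,7S)-2-methoxy-8,8-dimethyl-3,5,7-tris(3-methylbut-2-en-1-yl)bicyclo[3.3.1]non-2-ene-4,9-dione | CC(C)=CCC=1C(=O)[C@@]2(CC=C(C)C)C[C@H](CC=C(C)C)C(C)(C)[C@@H](C=1OC)C2=O | intermediate
19 | 2-methylpropanoyl chloride | CC(C)C(Cl)=O | starting material
20 | (1S,5R,7S)-2-methoxy-8,8-dimethyl-3,5,7-tris(3-methylbut-2-en-1-yl)-1-(2-methylpropanoyl)bicyclo[3.3.1]non-2-ene-4,9-dione | CC(C)=CCC=1C(=O)[C@@]2(CC=C(C)C)C[C@H](CC=C(C)C)C(C)(C)[C@@](C(=O)C(C)C)(C=1OC)C2=O | intermediate
21 | (1R,5R,7S)-4-hydroxy-8,8-dimethyl-3,5,7-tris(3-methylbut-2-en-1-yl)-1-(2-methylpropanoyl)bicyclo[3.3.1]non-3-ene-2,9-dione | CC(C)=CCC1=C(O)[C@@]2(CC=C(C)C)C[C@H](CC=C(C)C)C(C)(C)[C@@](C(=O)C(C)C)(C1=O)C2=O | target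

**Step count and risks**
Total step count: 9. Longest linear sequence: 9 steps (1 to 21).

Steps most likely to fail:

1. Step 4 (proposed new method). The risks are loss of enantiocontrol through an uncatalysed cyclisation of free enal 10, poor π-facial discrimination in the hindered 2-substituted iminium ion, and diversion of the endo-formyl epimer into an aldol adduct with C3. The predicted sense of induction rests on a steric-shielding model; if it proves opposite, the (S)-catalyst would be used. The fallback sets out from 8 and uses only known chemistry. Amine-catalysed α-methylenation with aqueous formaldehyde, pyrrolidine and propanoic acid, followed by K2CO3 in MeOH to complete the base-mediated dearomatising Michael addition, should give the racemic aldehyde F1. Condensation of this with (1R,2R)-N,N'-dimethyl-1,2-diphenylethane-1,2-diamine should give two diastereomeric imidazolidines that are separated by chromatography, the one with the (1S,5R,7S) core being the aminal F2. Mild aqueous acid hydrolysis of this aminal comes back to the route at 11.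

2. Step 8. The risks are incomplete deprotonation of the bridgehead C1–H next to the quaternary C8 and consumption of the acid chloride by the amide base (ketene formation), so that C-acylation at the congested bridgehead stalls. The fallback sets out from 18: the bridgehead lithium species is trapped with the smaller electrophile 2-methylpropanal to give the bridgehead carbinol F3 (mixture of carbinol epimers), and Dess–Martin oxidation of this alcohol comes back to the route at 20.

3. Step 2. The risks are over-alkylation at ring carbons that are already substituted (dearomatisation to gem-diprenyl triones), O-prenylation and air oxidation of the electron-rich phenolate. The fallback sets out from 3 and changes the prenyl donor and the mechanism: acid-mediated Friedel–Crafts prenylation with 2-methylbut-3-en-2-ol and BF3·OEt2 in 1,4-dioxane at rt, which leaves the lactone closed and comes back to the route at 7; it makes no compound outside the list (F0).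

**Further compounds**
F1 | step 4 | rac-(1S*,5R*,7S*)-4-hydroxy-8,8-dimethyl-3,5-bis(3-methylbut-2-en-1-yl)-2,9-dioxobicyclo[3.3.1]non-3-ene-7-carbaldehyde (racemate of 11) | CC(C)=CCC1=C(O)C2(CC=C(C)C)CC(C=O)C(C)(C)C(C1=O)C2=O
F2 | step 4 | (1S,5R,7S)-7-[(4R,5R)-1,3-dimethyl-4,5-diphenylimidazolidin-2-yl]-4-hydroxy-8,8-dimethyl-3,5-bis(3-methylbut-2-en-1-yl)bicyclo[3.3.1]non-3-ene-2,9-dione | CC(C)=CCC1=C(O)[C@@]2(CC=C(C)C)C[C@H](C3N(C)[C@H](c4ccccc4)[C@@H](c4ccccc4)N3C)C(C)(C)[C@@H](C1=O)C2=O
F3 | step 8 | (1R,5R,7S)-1-(1-hydroxy-2-methylpropyl)-2-methoxy-8,8-dimethyl-3,5,7-tris(3-methylbut-2-en-1-yl)bicyclo[3.3.1]non-2-ene-4,9-dione (carbinol epimers) | CC(C)=CCC=1C(=O)[C@@]2(CC=C(C)C)C[C@H](CC=C(C)C)C(C)(C)[C@@](C(O)C(C)C)(C=1OC)C2=O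
F0 | step 2 | none | none
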